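The target is made from a nucleophile charged as protonated nucleophile, so each target takes two free base: one to release the nucleophile and one to hold the acid set free by the step. Call the base allowance the part of the charged electrophile that the free base can pay for, c(free base)/(2 c(electrophile)), which is the level at which target should stall wherever it stands below one. It is 0.548 for summer and 1.10 for dusk.

common to all: electrophile 0.21 M; protonated nucleophile 0.231 M
- red: free base 0.30 M; run made earlier
- grey: free base 0.68 M; run made earlier
- summer: free base 0.230 M; time 4.0 h
- dusk: free base 0.460 M; time 4.0 h

| run | time / h | electrophile / % | target / % |
|---|---|---|---|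
| red | 0.333 | 32 | 54 |
| red | 1.00 | 14 | 63 |
| red | 2.00 | 10 | 71 |
| red | 3.00 | 8 | 69 |
| red | 4.00 | 5 | 71 |
| grey | 0.833 | 6 | 77 |
| grey | 1.50 | 4 | 86 |
| grey | 2.50 | 1 | 86 |
| grey | 3.00 | 0 | 85 |
| grey | 4.00 | 0 | 85 |

(scatter of a reading: 1.5 percentage points)

- percentages count the electrophile that a species holds: one homo dimer counts as two
- candidate steps: 2 electrophile -> homo dimer; electrophile + nucleophile -> acid set free + target; nucleophile + acid set free <-> protonated nucleophile; electrophile + acid set free -> side product; acid set free + free base <-> salt of the base

* part of the electrophile that has reacted at the end, summer
* part of the electrophile that has reacted at the end, dusk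
* what raising the concentration of free base from its lowest to its highest value here does to the part of the electrophile that has reacted (changes below 5 percentage points count as none) (no change / it falls / it rises)

The red run tests it: its allowance of 0.714 stands close to its reading of 71% target. One number is not enough, though. The grey run has an allowance of 1.62, yet its target stops at 85% with 0% electrophile left, so another route took about 15.0%.

The allowance still sorts the flasks. Summer's is lower than red's, and red kept 5% electrophile at 4.00 h, so summer should end with more left and below 95.0% reacted. Dusk's is above one, as in grey, so its electrophile should end close to grey's reading of 0%. This reckoning gives a rough ceiling for summer and a direction. The forecast commits further, with 88% for summer, 99% for dusk and "it rises", on the ground of a “strong-base proton balance”.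

The flasks give 89.9% for summer and 99.4% for dusk: it rises, by 9.6 percentage points.

    2 electrophile → homo dimer (k = 9.26 × 10⁻⁴ M⁻¹ s⁻¹)
    electrophile + nucleophile → acid set free + target (k = 0.00945 M⁻¹ s⁻¹)
    nucleophile + acid set free ⇌ protonated nucleophile, settled at all times (K = 14700 M⁻¹)
    electrophile + acid set free → side product (k = 6.04 × 10⁻⁵ M⁻¹ s⁻¹)
    acid set free + free base ⇌ salt of the base, settled at all times (K = 46000 M⁻¹)

Summer holds 56.2% target at its allowance of 0.548, and free base is the limiting reagent, with 0.29% of it left. In summer the target step uses electrophile 3.6 times as fast as the homo dimer step just after the start, but 0.24 times as fast at 4.00 h. A neighbour of summer charged with 0.58 M of free base has an allowance of 1.38 and ends with 85.6% target and 0.22% of its electrophile left.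

The runs were computed with made-up constants; scatter was added.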